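The flask is closed, so I count by difference: each point of substrate lost has gone somewhere, and I ask what part of it appears as mono adduct.

| flask | substrate | partner | temperature | remark | time |
|---|---|---|---|---|---|
| Tuesday's | 1 M | 0.72 M | −15 °C | run made earlier |  |
| Monday's | 1 M | 1.9 M | 0 °C | run made earlier |  |
| grey | 1.0 M | 1.00 M | 0 °C |  | 80 min |
| ochre | 1.0 M | 3.00 M | 0 °C |  | 20 min |

| run | time / min | mono adduct / % | substrate / % |
|---|---|---|---|
| Tuesday's | 12.0 | 0 | 97.2 |
| Tuesday's | 25.0 | 0.7 | 96.1 |
| Tuesday's | 30.0 | 3.4 | 94.2 |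
| Tuesday's | 50.0 | 2.4 | 90.5 |
| Tuesday's | 60.0 | 3.1 | 89.0 |
| Tuesday's | 80.0 | 4.3 | 84.7 |
| Monday's | 2.00 | 0.5 | 93.8 |
| Monday's | 6.00 | 4.0 | 82.0 |
| Monday's | 12.0 | 9.3 | 69.3 |
| Monday's | 15.0 | 9.2 | 63.2 |
| Monday's | 25.0 | 17.6 | 50.2 |
| Monday's | 30.0 | 18.2 | 44.0 |
| Monday's | 40.0 | 20.3 | 34.4 |

(scatter of a reading: 1 percentage point)

- a reading or a percentage of mono adduct counts all its forms, free or not
- a reading of substrate is of its free form alone

1. which of the two ends with the higher amount of mono adduct, in percent of the substrate charged ("neither" if they lie within 2 percentage points) (grey / ochre / neither)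
2. mono adduct at the end, in percent of the substrate charged, grey
3. mono adduct at the end, in percent of the substrate charged, ochre

- Monday's reading at 40.0 min shows 20.3% mono adduct with 34.4% substrate left, so the yield share, mono adduct found per substrate lost (a selectivity), is 0.309.
- At 12.0 min the same run gives 0.303. That is close, so I freeze the share and need just the loss in each flask.
- My first way to the loss holds partner at its charge. Monday's run then gives a constant of 0.0161 M⁻¹ min⁻¹ at 12.0 min but 0.0140 M⁻¹ min⁻¹ at 40.0 min, a drift downward.
- My second way assumes partner is used one for one with substrate, which on that assumption takes Monday's partner from 1.9 M to 1.24 M at 40.0 min. Its second-order constant reads 0.0176 M⁻¹ min⁻¹ at 12.0 min and 0.0179 M⁻¹ min⁻¹ at 40.0 min. These two readings lie close, so the first way is the one that cheats.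
- The choice matters. Frozen partner has grey losing 67.5% and ochre 56.9%, which puts grey ahead by 3.3 percentage points, beyond the margin of 2 points.
- Spent partner has grey losing 58.9% and ochre 61.0%. With the share, I commit to 18.2% for grey and 18.8% for ochre, a tie within the margin.
- The forecast says neither, with grey at 20% (16% to 24%) and ochre at 18.5% (14% to 23%). Its ground: “If all the steps are first order in partner, selectivity depends only on conversion, so both runs should give about 19–20%.” It puts grey slightly ahead, whereas I put ochre slightly ahead.
- Grey ends at 19.1% and ochre at 19.3%, so the answer is neither. Substrate stands at 40.3% in grey and 39.8% in ochre, while partner stands at 45% and 82% of its own charge.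

    substrate + partner → other mono adduct (k = 0.00690 M⁻¹ min⁻¹, Ea = 60.0 kJ mol⁻¹)
    substrate + partner → mono adduct (k = 0.00560 M⁻¹ min⁻¹, Ea = 74.0 kJ mol⁻¹)
    partner → decomposed reagent (k = 0.00210 min⁻¹, Ea = 80.0 kJ mol⁻¹)
    partner + other mono adduct → double product (k = 2.00 × 10⁻⁴ M⁻¹ min⁻¹, Ea = 68.0 kJ mol⁻¹)
    partner + mono adduct → double product (k = 0.00410 M⁻¹ min⁻¹, Ea = 63.0 kJ mol⁻¹)
    substrate + mono adduct ⇌ idle adduct, settled at all times (K = 16.0 M⁻¹, ΔH = −52.0 kJ mol⁻¹)
    (constants at 0 °C)

- The share of 0.309 on grey's 59.7% conversion gives 18.4%. In a flask like ochre with 0.75 M of partner, substrate ends at 79.3%, so the share gives 6.40%, and that flask holds 6.55%, all forms counted.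

(All runs stem from a simulated flask on assumed constants, noise included.)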